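## Structural features

The target is one benzene ring with all six positions substituted. In the numbering used here and kept for every intermediate, C1 carries the hydroxymethyl carbon C7, C2 bromine, C3 methoxy, C4 hydroxy, C5 bromine and C6 bromine (2,5,6-tribromovanillyl alcohol). There is no second ring, no chain longer than one carbon and no stereocentre, so the whole problem is the order of six neighbours around one ring. The oxygens on C3 and C4 differ only by a methyl group, so any plan that passes through a symmetric C3/C4 pair must tell them apart later with nothing nearby to help. The fragile unit is the 4-hydroxybenzyl alcohol (C4–OH para to C1–C7–OH). It ionises easily to a para-quinone methide, exchanges its benzylic oxygen under acid, and invites ipso attack at C1 with loss of C7. The three C–Br bonds also exclude organolithium reagents and strong reductants late in the route. C5 (ortho to the phenol) and C6 (para to the methoxy group) are sites an electrophile finds by itself. C2 is meta to the phenol and wedged between C1 and C3, so the contiguous triad C7–C1 / C2–Br / C3–OMe is the real difficulty. The key step exploits this triad: if the C1–C2 bond is written as the triple bond of an aryne, the neighbouring methoxy oxygen on C3 decides that a carbon nucleophile enters at C1 and that the metal, and hence the bromine, ends on C2.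

## Logic of the disconnections

**14 back to 10.**
- Bonds cut: C5–Br and C6–Br.
- Reason: these are the only two free ring positions of 10, and each is activated (C5 ortho to C4–OH, C6 para to C3–OMe). Exhaustive bromination therefore cannot err in position.
- Gain: a tribromide becomes a monobromide with two ring hydrogens.
- Demand: the C1–C7 bond must survive an electrophile that can attack para to the phenol. The forward step lets the HBr it generates mask C7–OH as C7–Br (12), then returns the oxygen from water through 13.

**10 back to 8 (through 9).**
- Bonds changed: C7–O becomes C7–Si, and the C4–O–H bond becomes C4–O–Si.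
- Reason: a hydroxymethyl anion is no reagent, but its silicon-masked form is, and both polar groups must be silent towards organometallic species.
- Gain: the acid-sensitive 4-hydroxybenzyl alcohol appears only two steps before the end.
- Demand: the oxidation of C7–Si must leave C2–Br alone, and the phenol should be released after the peroxide stage.

**8 back to 2 and 4 (through 5, 6 and 7): the key disconnection.**
- Bonds cut: C1–C7 and C2–Br, both in one operation.
- Reason: they lie on neighbouring carbons next to C3–OMe, which is exactly the pattern a polarised C1≡C2 bond in 6 can take up.
- Gain: a ring with four contiguous substituents falls back to a trisubstituted fluoroarene and a one-carbon reagent. The hindered bromine is placed without any electrophilic substitution.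
- In one sentence: the route is the three-component capture of 6, released from 2, by a carbon nucleophile at C1 and a bromine donor at C2.
- Demand: 6 must arise from one site only (5), 4 must add at C1 only, and 7 must persist until it is brominated.

**4 back to 3.**
- Bond cut: C7–Mg, traced to C7–Cl.
- Reason and gain: 3 is a commercial chloride and the metal insertion is a single operation.
- Demand: the Si–O bond of 3 must tolerate the Grignard function of 4.

**2 back to 1.**
- Bond cut: the O–Si bond on the C4 oxygen.
- Reason and gain: 1 is commercial and already holds C3–OMe and C4–OH differentiated, with fluorine on C1 as the later leaving group.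
- Demand: the protecting group must resist nBuLi and must not direct lithiation to C5.

## Other disconnections considered

**Alternative 1:** the first plan that comes to mind.
- Cut: all three C–Br bonds.
- Forward key step: exhaustive electrophilic bromination of vanillin A1 to 2,5,6-tribromovanillin A2, then hydride reduction of the aldehyde to 14.
- Merit: this plan is shorter.
- Ground for preferring the chosen plan: the last bromine must enter C2 of a ring that already carries a formyl group and two bromines. C2 is meta to the phenol and sits between two substituents. Forcing conditions are therefore expected, under which ipso attack para to the phenol and ether cleavage can compete. All positional information also comes from exhaustion rather than control. The chosen plan places C2–Br under the control of the neighbouring methoxy group and leaves only the two naturally reactive positions to electrophilic substitution.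

**Alternative 2:**
- Cut: the ring itself, at C1–C2 and C5–C6.
- Forward key step: Diels–Alder reaction of 2,5-dibromo-3,4-dimethoxythiophene 1,1-dioxide A3 (C2 to C5) with methyl 3-bromopropiolate A4 (C6 and C1). Cheletropic loss of the sulfonyl bridge then gives methyl 2,3,6-tribromo-4,5-dimethoxybenzoate A5, with all six substituents in place.
- Merit: the palindromic Br–O–O–Br edge C2–C5 makes the diene symmetric, so no regiochemistry arises.
- Ground for preferring the chosen plan:
  - The same symmetry erases the only difference between the two oxygens. A5 would need one of two methyl ethers with identical neighbours to be cleaved.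
  - The only handle is the para ester on C1. It is twisted out of conjugation by the bromines on C2 and C6, so the two phenoxides should be nearly equal leaving groups.
  - An unsymmetric diene would bring the regiochemistry back, and the stronger donor on C3 should steer the ester para to itself, which is the wrong way.
  - The plan also needs S-oxidation of an electron-rich dibromothiophene, a heat-sensitive bromoalkyne and an ester reduction, so it is longer.

**Alternative 3:**
- Cut: the same two bonds (C1–C7 and C2–Br), but last, with the bromines on C5 and C6 already present.
- Forward key step: deprotonation of (4,5,6-tribromo-2-methoxyphenoxy)triisopropylsilane A6 at its only ring C–H (C2), loss of the C1 bromide as its lithium salt to give 5,6-dibromo-3-methoxy-4-(triisopropylsilyloxy)benzyne A7, then addition of 4 and a bromine donor.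
- Merit: this would be more convergent.
- Ground for preferring the chosen plan:
  - In A7 the triple bond is flanked by OMe on C3 and by Br on C6. These two σ-acceptors polarise it in opposite senses, so the side on which carbon adds is no longer decided.
  - Addition at C2 would leave the metal on C1 beside C6–Br, from which a second elimination can start.
  - Every aryl-metal species present could exchange with C–Br bonds and scramble the bromine pattern.
  - The chosen plan keeps hydrogen on C6 at the aryne stage, so a single substituent governs the addition.

Key step: step 3

Remark: the SMILES holds no stereocentre and no double-bond geometry, so no configuration has to be set. Compounds 1 and 3 are taken as commercial.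

## Route

Step 1
Reactants: 1 4-fluoro-2-methoxyphenol
Product: 2 (4-fluoro-2-methoxyphenoxy)triisopropylsilane
Conditions: iPr3SiCl, imidazole, DMF, rt
Reagents that add atoms: triisopropylsilyl chloride, CC(C)[Si](Cl)(C(C)C)C(C)C
Why: Standard imidazole-promoted silylation of a phenol. The bulky silyl ether should withstand nBuLi at –78 °C and Grignard reagents at rt, and it neither coordinates lithium nor leaves room for metalation at C5.

Step 2
Reactants: 3 (chloromethyl)(isopropoxy)dimethylsilane
Product: 4 [(isopropoxydimethylsilyl)methyl]magnesium chloride (THF solution, titrated and used directly)
Conditions: Mg turnings, THF, rt to 45 °C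
Reagents that add atoms: magnesium, [Mg]
Why: Grignard formation from a primary α-silyl chloride. The hindered Si–OiPr bond is not attacked by the primary alkylmagnesium function, which makes 4 an established nucleophilic hydroxymethylating agent.

Step 3
Reactants: 2 (4-fluoro-2-methoxyphenoxy)triisopropylsilane; 4 [(isopropoxydimethylsilyl)methyl]magnesium chloride
Product: 8 {[2-bromo-3-methoxy-4-(triisopropylsilyloxy)phenyl]methyl}(isopropoxy)dimethylsilane, via aryllithium 5 (not isolated), via aryne 6 (not isolated), via arylmagnesium chloride 7 (not isolated)
Conditions: nBuLi, THF, –78 °C; 4 (3 equiv), –78 °C to rt; BrCl2CCCl2Br, –78 °C to rt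
Reagents that add atoms: 1,2-dibromo-1,1,2,2-tetrachloroethane, BrC(Cl)(Cl)C(Cl)(Cl)Br
Why: nBuLi removes H2 of 2, the only ring proton flanked by both the fluorine on C1 and the methoxy oxygen on C3 (cooperative ortho-lithiation), and 5 should persist at –78 °C. On warming, 5 loses LiF and releases 6, whose strained C1≡C2 bond has C3–OMe on one side and C6–H on the other, so a single substituent polarises it. The σ-withdrawing oxygen on C3 distorts the aryne so that C1 becomes the flatter, more electrophilic terminus, and the charge building up at C2 lies next to that oxygen, where it is stabilised inductively and by O–Mg contact; the carbon of 4 therefore bonds to C1 and magnesium ends on C2 in 7. Beside its C–Mg bond 7 has only a methoxy group and a CH2 group, hence no further elimination path, and it waits for the halogen donor, which transfers Br+ to C2. The closest known reaction type is the three-component coupling of 3-alkoxyarynes, released from ortho-lithiated fluoroarenes, with Grignard reagents and a final electrophile. No ring is closed and no stereocentre is formed. The step needs site selectivity in the lithiation (secured by F and OMe together and by the bulk of the silyl ether), regioselectivity in the addition (secured by OMe next to the triple bond and H on the far side) and chemoselectivity for 4 over 5 as the partner of 6 (secured by an excess of 4 and slow warming). A halogen-transfer reagent instead of Br2 spares the electron-rich ring and the benzylic C7–Si bond.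

Step 4
Reactants: 8 {[2-bromo-3-methoxy-4-(triisopropylsilyloxy)phenyl]methyl}(isopropoxy)dimethylsilane
Product: 10 2-bromo-4-hydroxy-3-methoxybenzyl alcohol, via silyl-protected benzyl alcohol 9 (not isolated)
Conditions: 30% H2O2, KF, KHCO3, THF/MeOH, rt; work-up; Bu4NF, THF, 0 °C
Reagents that add atoms: hydrogen peroxide, OO
Why: Tamao–Fleming oxidation: hydroperoxide adds to the fluoride-activated alkoxysilane and C7 migrates from silicon to oxygen, while the aryl bromide and both ethers are inert to buffered peroxide. Fluoride then cleaves the phenolic silyl ether of 9, a fast reaction because the phenoxide is a good leaving group from silicon.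

Step 5
Reactants: 10 2-bromo-4-hydroxy-3-methoxybenzyl alcohol
Product: 14 2,5,6-tribromo-4-hydroxy-3-methoxybenzyl alcohol, via dibromo alcohol 11 (not isolated), via tribromobenzyl bromide 12 (not isolated), via quinone methide 13 (not isolated)
Conditions: Br2 (2.2 equiv), AcOH/CH2Cl2, 0 °C to rt; evaporate; acetone/H2O, NaHCO3, rt
Reagents that add atoms: bromine, BrBr; water, O
Why: Electrophilic aromatic bromination fills the only two free positions, first C5 (ortho to the phenol, 11) and then C6 (para to the methoxy group), so no positional selectivity is asked for. The HBr formed turns the 4-hydroxybenzyl alcohol into its bromide 12, which cannot lose C7 after ipso attack at C1. In buffered aqueous acetone 12 undergoes 1,6-elimination to 13, and water adds to the exocyclic C7 (1,6-addition), which restores the aromatic ring and the alcohol.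

## Compound list

1 | 4-fluoro-2-methoxyphenol | COc1cc(F)ccc1O | starting material
2 | (4-fluoro-2-methoxyphenoxy)triisopropylsilane | COc1cc(F)ccc1O[Si](C(C)C)(C(C)C)C(C)C | intermediate
3 | (chloromethyl)(isopropoxy)dimethylsilane | CC(C)O[Si](C)(C)CCl | starting material
4 | [(isopropoxydimethylsilyl)methyl]magnesium chloride | CC(C)O[Si](C)(C)C[Mg]Cl | intermediate
5 | [6-fluoro-2-methoxy-3-(triisopropylsilyloxy)phenyl]lithium | COc1c([Li])c(F)ccc1O[Si](C(C)C)(C(C)C)C(C)C | intermediate
6 | 3-methoxy-4-(triisopropylsilyloxy)benzyne (1,2-didehydrobenzene, triple bond C1≡C2) | COC1=C(O[Si](C(C)C)(C(C)C)C(C)C)C=CC#C1 | intermediate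
7 | {6-[(isopropoxydimethylsilyl)methyl]-2-methoxy-3-(triisopropylsilyloxy)phenyl}magnesium chloride | COc1c([Mg]Cl)c(C[Si](C)(C)OC(C)C)ccc1O[Si](C(C)C)(C(C)C)C(C)C | intermediate
8 | {[2-bromo-3-methoxy-4-(triisopropylsilyloxy)phenyl]methyl}(isopropoxy)dimethylsilane | COc1c(Br)c(C[Si](C)(C)OC(C)C)ccc1O[Si](C(C)C)(C(C)C)C(C)C | intermediate
9 | [2-bromo-3-methoxy-4-(triisopropylsilyloxy)phenyl]methanol | COc1c(Br)c(CO)ccc1O[Si](C(C)C)(C(C)C)C(C)C | intermediate
10 | 2-bromo-4-hydroxy-3-methoxybenzyl alcohol | COc1c(O)ccc(CO)c1Br | intermediate
11 | 2,5-dibromo-4-hydroxy-3-methoxybenzyl alcohol | COc1c(O)c(Br)cc(CO)c1Br | intermediate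
12 | 2,5,6-tribromo-4-hydroxy-3-methoxybenzyl bromide | COc1c(O)c(Br)c(Br)c(CBr)c1Br | intermediate
13 | 2,3,5-tribromo-6-methoxy-4-methylidenecyclohexa-2,5-dien-1-one | COC1=C(Br)C(=C)C(Br)=C(Br)C1=O | intermediate
14 | 2,5,6-tribromo-4-hydroxy-3-methoxybenzyl alcohol, systematic name (2,3,6-tribromo-4-hydroxy-5-methoxyphenyl)methanol | COc1c(O)c(Br)c(Br)c(CO)c1Br | target

## Step count and least certain steps

Total step count: 5. Longest linear sequence: 4 (steps 1, 3, 4 and 5). Step 2 prepares the one-carbon reagent.

**Step 3 (key step).**
- The most likely failure is consumption of the aryne by partners other than 4. The α-silyl Grignard reagent is only a moderate nucleophile, so addition of still unreacted aryllithium to the triple bond (biaryl formation) can compete.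
- Attack of the aryllithium on the Si–O bond of 4 before fluoride loss can also compete.
- The hindered arylmagnesium species may abstract a proton from the medium before the bromine transfer.
- Fallback, from 2, gives up the aryne:
  - Kumada–Corriu coupling of the C1–F bond with 4 (NiCl2(dppp), THF, reflux) should give isopropoxy{[3-methoxy-4-(triisopropylsilyloxy)phenyl]methyl}dimethylsilane F1.
  - Tamao–Fleming oxidation without fluoride (30% H2O2, KHCO3, THF/MeOH) should give [3-methoxy-4-(triisopropylsilyloxy)phenyl]methanol F2.
  - Directed ortho-lithiation of F2 follows (nBuLi, 2.2 equiv, Et2O, 0 °C to rt). The lithium alkoxide on C7 and the methoxy oxygen on C3 both point to C2. Quenching with BrCl2CCCl2Br comes back to the route at 9.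

**Step 4.**
- The most likely failure is fluoride- or base-induced protodesilylation at C7. A benzylic carbon bearing an ortho bromine is a fair leaving group from pentacoordinate silicon, so this can compete with the 1,2-shift to oxygen.
- Premature loss of the phenolic silyl group would also expose an electron-rich phenol to peroxide.
- Fallback, from 2, changes the one-carbon synthon so that no C–Si oxidation is needed. Step 3 is run with vinylmagnesium bromide in place of 4 and the same bromine donor, to give 2-bromo-1-ethenyl-3-methoxy-4-(triisopropylsilyloxy)benzene F3. Ozonolysis with reductive work-up (ozone, CH2Cl2/MeOH, –78 °C; NaBH4) comes back to the route at 9.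

**Step 5.**
- The most likely failure is ipso attack of bromine at C1, para to the phenol, with loss of C7 before the alcohol has been masked.
- Friedel–Crafts self-alkylation is also possible while C5 or C6 of a second molecule is still free, because the 4-hydroxybenzyl system ionises easily in acid.
- During the hydrolysis, capture of the quinone methide by phenoxide instead of water would lead to oligomers, so high dilution in a water-rich medium is advisable.
- Fallback, from 10, removes the ionisable benzylic position before bromination. Oxidation (DDQ, dioxane, rt) should give 2-bromo-4-hydroxy-3-methoxybenzaldehyde F4. Bromination (Br2, AcOH, 50 °C) fills C5 and C6 to give the tribromoaldehyde A2. Reduction (NaBH4, THF/EtOH, 0 °C) comes back to the route at 14.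

## Further compounds

F1 | step 3 | isopropoxy{[3-methoxy-4-(triisopropylsilyloxy)phenyl]methyl}dimethylsilane | COc1cc(C[Si](C)(C)OC(C)C)ccc1O[Si](C(C)C)(C(C)C)C(C)C
F2 | step 3 | [3-methoxy-4-(triisopropylsilyloxy)phenyl]methanol | COc1cc(CO)ccc1O[Si](C(C)C)(C(C)C)C(C)C
F3 | step 4 | 2-bromo-1-ethenyl-3-methoxy-4-(triisopropylsilyloxy)benzene | C=Cc1ccc(O[Si](C(C)C)(C(C)C)C(C)C)c(OC)c1Br
F4 | step 5 | 2-bromo-4-hydroxy-3-methoxybenzaldehyde | COc1c(O)ccc(C=O)c1Br
A1 | alternative 1 | vanillin (4-hydroxy-3-methoxybenzaldehyde) | COc1cc(C=O)ccc1O
A2 | alternative 1 | 2,5,6-tribromovanillin (2,3,6-tribromo-4-hydroxy-5-methoxybenzaldehyde) | COc1c(O)c(Br)c(Br)c(C=O)c1Br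
A3 | alternative 2 | 2,5-dibromo-3,4-dimethoxythiophene 1,1-dioxide | COC1=C(Br)S(=O)(=O)C(Br)=C1OC
A4 | alternative 2 | methyl 3-bromopropiolate | COC(=O)C#CBr
A5 | alternative 2 | methyl 2,3,6-tribromo-4,5-dimethoxybenzoate | COC(=O)c1c(Br)c(Br)c(OC)c(OC)c1Br
A6 | alternative 3 | (4,5,6-tribromo-2-methoxyphenoxy)triisopropylsilane | COc1cc(Br)c(Br)c(Br)c1O[Si](C(C)C)(C(C)C)C(C)C
A7 | alternative 3 | 5,6-dibromo-3-methoxy-4-(triisopropylsilyloxy)benzyne | COC1=C(O[Si](C(C)C)(C(C)C)C(C)C)C(Br)=C(Br)C#C1
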